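**Retrosynthetic overview** (target numbered as a hexahydroazulene: C3 carbinol carbon with isopropyl, C3a, C4 ester carbon, C6=C7 double bond, C8a methyl-bearing fusion carbon)

1. Ester C–O at C4 is cut back to the diol and 3,4-dimethoxybenzoyl chloride; the C3–isopropyl bond is cut back to a C3 ketone, to be attacked from the face opposite to the angular C8a methyl.
2. The seven-membered ring (C3a, C4, C5, C6, C7, C8, C8a) is opened at C6=C7 by ring-closing metathesis. The feature that allows this is the trisubstituted C6=C7 double bond, which lies inside that ring between the methylene groups C5 and C8 and two bonds away from every stereocentre; the trans C3a/C8a fusion can therefore be set in the open diene, whereas closure at C3a or C8a through a tether could only give the cis-fused ring.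
3. The diene, a 2,3-trans cyclopentanone with methyl and allyl on the quaternary carbon and a 1-hydroxy-3-methylbut-3-enyl arm on the α-carbon, comes from one three-component operation: copper-catalysed enantioselective conjugate methylation of 3-allylcyclopent-2-en-1-one and aldol capture of the enolate by 3-methylbut-3-enal.
4. Ring order: the cyclopentane ring and the arene are bought; the seven-membered ring is the only ring made and is closed last.

Key step: step 4

Assumption: the sense of induction of the copper–aminophosphine catalyst on enone 3 is taken from related 3-alkylcycloalkenones; the ligand enantiomer meant is the one that gives the (R)-configured quaternary carbon.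

**Step 1**
Reactants: 1 3-ethoxycyclopent-2-en-1-one
Product: 3 3-(prop-2-en-1-yl)cyclopent-2-en-1-one, via magnesium alkoxide adduct 2 (not isolated)
Conditions: allylMgBr, THF, 0 °C; then 1 M HCl, 0 °C, short contact
Reagents that add atoms: allylmagnesium bromide, C=CC[Mg]Br; water, O
Why: Stork–Danheiser enone synthesis: the allyl Grignard reagent should add 1,2 to the vinylogous ester carbonyl and cold dilute acid should hydrolyse the enol ether of adduct 2 with loss of the tertiary hydroxyl to give the β-allyl enone, short contact with acid keeping the allyl double bond out of conjugation; no stereocentre is formed.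

**Step 2**
Reactants: 4 3-methylbut-3-en-1-ol
Product: 5 3-methylbut-3-enal
Conditions: Dess–Martin periodinane, CH2Cl2, 0 °C to rt; filtered solution used at once
Reagents that add atoms: none
Why: Dess–Martin oxidation: the neutral, non-aqueous oxidant should stop at the aldehyde and should not move the 1,1-disubstituted double bond into conjugation; no stereocentre is formed.

**Step 3**
Reactants: 3 3-(prop-2-en-1-yl)cyclopent-2-en-1-one; 5 3-methylbut-3-enal
Product: 7 (2S,3R)-2-[(1S)-1-hydroxy-3-methylbut-3-en-1-yl]-3-methyl-3-(prop-2-en-1-yl)cyclopentan-1-one, via aluminium enolate 6 (not isolated)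
Conditions: Me3Al (1.3 equiv), copper thiophene-2-carboxylate (CuTC, C5H3CuO2S, 2 mol %), chiral SimplePhos-type aminophosphine ligand (4 mol %), Et2O, −30 °C; then 5, THF, −78 °C; aq. potassium sodium tartrate
Reagents that add atoms: trimethylaluminium, C[Al](C)C
Why: Tandem copper-catalysed asymmetric conjugate addition and aldol reaction (three-component coupling): the chiral copper–aminophosphine catalyst should deliver methyl to one face of the β-carbon and so set the quaternary centre (C8a, R), and the cyclic (E)-aluminium enolate 6 should add to the aldehyde through a closed Zimmerman–Traxler transition state on the face opposite to the allyl arm, the larger group at the neighbouring quaternary carbon, which sets the α-carbon (C3a, S, trans to allyl) and the anti-configured carbinol carbon (C4, S).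

**Step 4**
Reactants: 7 (2S,3R)-2-[(1S)-1-hydroxy-3-methylbut-3-en-1-yl]-3-methyl-3-(prop-2-en-1-yl)cyclopentan-1-one
Product: 8 (3aR,8S,8aS)-8-hydroxy-3a,6-dimethyl-3,3a,4,7,8,8a-hexahydroazulen-1(2H)-one
Conditions: second-generation Grubbs catalyst RuCl2(H2IMes)(PCy3)(=CHPh) (5 mol %), 1,4-benzoquinone (10 mol %), CH2Cl2, 5 mM, 40 °C
Reagents that add atoms: none
Why: Olefin metathesis by the Chauvin mechanism: the ruthenium alkylidene should load onto the monosubstituted allyl double bond and then close, by [2+2] cycloaddition and cycloreversion, onto the 1,1-disubstituted double bond of the other arm with loss of ethene. The closest known reaction type is ring-closing metathesis of an allyl/2-methylallyl diene to a methyl-substituted cycloalkene with second-generation ruthenium carbenes. One ring is closed, the seven-membered carbocycle, by formation of the endocyclic C6=C7 double bond between the terminal carbons of the two arms; its Z geometry is imposed by the ring size. No stereocentre is formed or touched: the trans fusion (C3a, C8a) and the carbinol centre C4 come unchanged from 7, since the reacting carbons are two bonds away from them. The step needs ring closure to win over dimerisation and the double bond to stay at C6=C7; the vicinal arrangement of the two arms on the cyclopentanone next to a quaternary carbon, high dilution, and benzoquinone as a hydride scavenger should secure this.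

**Step 5**
Reactants: 8 (3aR,8S,8aS)-8-hydroxy-3a,6-dimethyl-3,3a,4,7,8,8a-hexahydroazulen-1(2H)-one
Product: 9 (3R,3aS,4S,8aR)-6,8a-dimethyl-3-(propan-2-yl)-1,2,3,3a,4,5,8,8a-octahydroazulene-3,4-diol (jaeschkeanadiol)
Conditions: iPrMgCl (3.5 equiv), LaCl3·2LiCl (0.3 equiv), THF, −20 to 0 °C; aqueous work-up
Reagents that add atoms: isopropylmagnesium chloride, CC(C)[Mg]Cl
Why: Lanthanum chloride-promoted Grignard 1,2-addition to a ketone (the lanthanum salt should suppress enolisation and β-hydride reduction): after deprotonation of the hydroxyl the nucleophile should attack the cyclopentanone from the face opposite to the pseudoaxial angular methyl at C8a, the face of the C3a hydrogen, so that the new hydroxyl ends cis to methyl and to the C4 arm and C3 becomes R.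

**Step 6**
Reactants: 9 (3R,3aS,4S,8aR)-6,8a-dimethyl-3-(propan-2-yl)-1,2,3,3a,4,5,8,8a-octahydroazulene-3,4-diol; 10 3,4-dimethoxybenzoyl chloride
Product: 11 (3R,3aS,4S,8aR)-3-hydroxy-6,8a-dimethyl-3-(propan-2-yl)-1,2,3,3a,4,5,8,8a-octahydroazulen-4-yl 3,4-dimethoxybenzoate
Conditions: Et3N, DMAP (cat.), CH2Cl2, 0 °C to rt
Reagents that add atoms: none
Why: DMAP-catalysed acylation of an alcohol with an acid chloride (nucleophilic acyl substitution): only the secondary C4 hydroxyl should react, the tertiary C3 hydroxyl being too hindered, and the C4–O bond is not broken, so the configuration is retained.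

**Compound list**

1 | 3-ethoxycyclopent-2-en-1-one | CCOC1=CC(=O)CC1 | starting material
2 | bromomagnesium 3-ethoxy-1-(prop-2-en-1-yl)cyclopent-2-en-1-olate (racemic 1,2-adduct) | C=CCC1(O[Mg]Br)C=C(OCC)CC1 | intermediate
3 | 3-(prop-2-en-1-yl)cyclopent-2-en-1-one | C=CCC1=CC(=O)CC1 | intermediate
4 | 3-methylbut-3-en-1-ol | CC(=C)CCO | starting material
5 | 3-methylbut-3-enal | CC(=C)CC=O | intermediate
6 | dimethylaluminium (3R)-3-methyl-3-(prop-2-en-1-yl)cyclopent-1-en-1-olate | C=CC[C@@]1(C)CCC(O[Al](C)C)=C1 | intermediate
7 | (2S,3R)-2-[(1S)-1-hydroxy-3-methylbut-3-en-1-yl]-3-methyl-3-(prop-2-en-1-yl)cyclopentan-1-one | O[C@@H](CC(C)=C)[C@H]1C(=O)CC[C@]1(C)CC=C | intermediate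
8 | (3aR,8S,8aS)-8-hydroxy-3a,6-dimethyl-3,3a,4,7,8,8a-hexahydroazulen-1(2H)-one | O[C@H]1CC(C)=CC[C@@]2(C)CCC(=O)[C@H]12 | intermediate
9 | (3R,3aS,4S,8aR)-6,8a-dimethyl-3-(propan-2-yl)-1,2,3,3a,4,5,8,8a-octahydroazulene-3,4-diol | O[C@H]1CC(C)=CC[C@@]2(C)CC[C@@](O)(C(C)C)[C@H]12 | intermediate
10 | 3,4-dimethoxybenzoyl chloride | COc1ccc(C(Cl)=O)cc1OC | starting material
11 | (3R,3aS,4S,8aR)-3-hydroxy-6,8a-dimethyl-3-(propan-2-yl)-1,2,3,3a,4,5,8,8a-octahydroazulen-4-yl 3,4-dimethoxybenzoate | COc1ccc(C(=O)O[C@H]2CC(C)=CC[C@@]3(C)CC[C@@](O)(C(C)C)[C@H]23)cc1OC | target

**Step count and risks**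

Total step count: 6. Longest linear sequence: 5 steps (1 → 3 → 7 → 8 → 9 → 11).

The three steps most likely to fail:

Step 3 (three-component coupling). Proton transfer from the enolisable aldehyde to enolate 6 and methyl transfer from residual trimethylaluminium to the aldehyde would lower conversion. Weak discrimination between the methyl and allyl faces of the enolate, or an open transition state, would give C3a/C4 diastereomers. The fallback sets out from 7 as the mixture of diastereomers. Oxidation with Dess–Martin periodinane (CH2Cl2, rt) should merge all isomers into one β-diketone, (3R)-3-methyl-2-(3-methylbut-3-enoyl)-3-(prop-2-en-1-yl)cyclopentan-1-one F1, whose α-carbon between the two carbonyl groups epimerises freely. Reduction of the side-chain carbonyl with a ketoreductase picked by screening (NADPH, glucose, glucose dehydrogenase, phosphate buffer with DMSO, 30 °C) under dynamic kinetic resolution should return one diastereomer. The fallback comes back to the route at 7, with both centres under enzyme control instead of substrate control.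

Step 5 (isopropyl addition). β-Hydride transfer from the secondary Grignard reagent and enolisation of the hindered ketone may outrun addition, and the metal aldolate may open by retro-aldol cleavage. The fallback sets out from 8. Isopropenylmagnesium bromide with LaCl3·2LiCl (THF, −20 °C), a smaller nucleophile without a transferable β-hydrogen, should give (3S,3aS,4S,8aR)-6,8a-dimethyl-3-(prop-1-en-2-yl)-1,2,3,3a,4,5,8,8a-octahydroazulene-3,4-diol F2. Hydrogenation with RhCl(PPh3)3 under H2 (benzene/ethanol, rt) should saturate the 1,1-disubstituted double bond and leave the trisubstituted ring double bond; the fallback comes back to the route at 9.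

Step 4 (ring-closing metathesis). Slow loading of the ruthenium carbene on the 1,1-disubstituted double bond would let dimerisation through the allyl group or hydride-induced double-bond migration compete, and the free β-hydroxy ketone may bind the metal or cleave by retro-aldol reaction. The fallback sets out from 7. The isopropyl group is added first (iPrMgCl, LaCl3·2LiCl, THF, −20 °C) to give the open diol (1R,2S,3R)-2-[(1S)-1-hydroxy-3-methylbut-3-en-1-yl]-3-methyl-1-(propan-2-yl)-3-(prop-2-en-1-yl)cyclopentan-1-ol F3, in which no ketone remains and a second fully substituted carbon turns the two arms toward each other. Ring-closing metathesis of F3 with the second-generation Grubbs catalyst RuCl2(H2IMes)(PCy3)(=CHPh) should then close the seven-membered ring, still as the last ring; the fallback comes back to the route at 9.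

**Further compounds**

F1 | step 3 | (3R)-3-methyl-2-(3-methylbut-3-enoyl)-3-(prop-2-en-1-yl)cyclopentan-1-one | C=C(C)CC(=O)C1C(=O)CC[C@]1(C)CC=C
F2 | step 5 | (3S,3aS,4S,8aR)-6,8a-dimethyl-3-(prop-1-en-2-yl)-1,2,3,3a,4,5,8,8a-octahydroazulene-3,4-diol | O[C@H]1CC(C)=CC[C@@]2(C)CC[C@@](O)(C(C)=C)[C@H]12
F3 | step 4 | (1R,2S,3R)-2-[(1S)-1-hydroxy-3-methylbut-3-en-1-yl]-3-methyl-1-(propan-2-yl)-3-(prop-2-en-1-yl)cyclopentan-1-ol | O[C@@H](CC(C)=C)[C@H]1[C@](O)(C(C)C)CC[C@]1(C)CC=C
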